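**Retrosynthetic overview**

1. The cycloheptenone and the gem-dimethylcyclopropane are closed together in the last step, from a dihydropyran carrying an (E)-ynenal arm and a 2-methylprop-1-enyl group (gold-catalysed enyne cyclisation with oxygen transfer).
2. The ynenal arm comes from aldol condensation of a pyran-acetaldehyde with prop-2-ynal; the 2-methylprop-1-enyl group comes from Wittig olefination of a ring formyl group.
3. The dihydropyran, with its three stereocentres and both acetates, comes from one enantioselective inverse-electron-demand oxa-Diels–Alder reaction of an ene-dial with a (Z)-enol acetate under a chiral metal-free acid.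
4. The ene-dial comes from furan-3-ylmethanol (acetylation, oxidative ring opening); the enol acetate from silyl-protected but-3-yn-1-ol and acetic acid.
5. Ring order: dihydropyran first, then the seven- and three-membered rings in one step.

The acid catalyst in step 4 is defined as the enantiomer that gives the (2S,3S,4R) adduct. Locants C-2 to C-6 are those of the dihydropyran ring (O-1, acetal carbon C-2).

**Step 1**
Reactants: 1 furan-3-ylmethanol
Product: 2 furan-3-ylmethyl acetate
Conditions: Ac2O, pyridine, DMAP (cat.), CH2Cl2, 0 °C to rt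
Reagents that add atoms: acetic anhydride CC(=O)OC(C)=O
Why: DMAP-catalysed acetylation of a primary alcohol is reliable and masks the hydroxyl so that it cannot add to the dialdehyde made next; no stereocenter is formed.

**Step 2**
Reactants: 2 furan-3-ylmethyl acetate
Product: 4 (2E)-2-(acetoxymethyl)but-2-enedial, via Z-enedial 3 (not isolated)
Conditions: dimethyldioxirane (1.1 equiv), acetone, −20 °C; then I2 (2 mol %), CH2Cl2, rt; used as a solution
Reagents that add atoms: dimethyldioxirane CC1(C)OO1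
Why: Oxidative furan ring opening (dioxirane epoxidation, collapse to the cis-enedial) followed by iodine-catalysed Z-to-E isomerisation gives the fumaraldehyde-type 1-oxadiene with the two formyl groups trans, as the cycloaddition needs; no stereocenter is formed.

**Step 3**
Reactants: 5 tert-butyl(but-3-yn-1-yloxy)dimethylsilane
Product: 6 (1Z)-4-[(tert-butyldimethylsilyl)oxy]but-1-en-1-yl acetate
Conditions: AcOH (1.2 equiv), Ru(η3-CH2C(CH3)CH2)2(Ph2P(CH2)4PPh2) (1 mol %), toluene, 65 °C
Reagents that add atoms: acetic acid CC(=O)O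
Why: Ruthenium-vinylidene catalysed anti-Markovnikov hydro-oxycarbonylation of a terminal alkyne gives the (Z)-enol ester selectively, and this Z geometry later becomes the 2,3-cis relationship of the pyran.

**Step 4**
Reactants: 4 (2E)-2-(acetoxymethyl)but-2-enedial; 6 (1Z)-4-[(tert-butyldimethylsilyl)oxy]but-1-en-1-yl acetate
Product: 7 [(2S,3S,4R)-2-acetoxy-3-{2-[(tert-butyldimethylsilyl)oxy]ethyl}-4-formyl-3,4-dihydro-2H-pyran-5-yl]methyl acetate
Conditions: imidodiphosphorimidate Brønsted acid (BINOL-derived, N-triflyl; 3 mol %) of the required handedness, 6 (1.5 equiv), CH2Cl2, 5 Å sieves, −60 °C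
Reagents that add atoms: none
Why: Proposed new method: an enantioselective inverse-electron-demand oxa-Diels–Alder reaction in which the confined chiral acid hydrogen-bonds the formyl group on the substituted carbon of 4 (a 1-oxadiene whose LUMO is lowered further by the second formyl group), the β-carbon of the (Z)-enol acetate attacks the unsubstituted diene terminus (the other terminus is fully substituted, which decides which formyl oxygen enters the ring) and the oxygen closes onto the acetoxy-bearing carbon through an asynchronous endo transition state in the chiral pocket; this fixes the absolute configuration, and since the dienophile is Z and the remaining formyl group sits "outside", acetate, side chain and formyl group end up all cis (2S,3S,4R); the closest known reaction types are chromium- and europium-Lewis-acid catalysed hetero-Diels–Alder reactions of enals with enol ethers and chiral Brønsted-acid catalysed hetero-Diels–Alder reactions, none shown for enol esters or ene-dials.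

**Step 5**
Reactants: 7 [(2S,3S,4R)-2-acetoxy-3-{2-[(tert-butyldimethylsilyl)oxy]ethyl}-4-formyl-3,4-dihydro-2H-pyran-5-yl]methyl acetate
Product: 8 [(2S,3S,4R)-2-acetoxy-3-{2-[(tert-butyldimethylsilyl)oxy]ethyl}-4-(2-methylprop-1-en-1-yl)-3,4-dihydro-2H-pyran-5-yl]methyl acetate
Conditions: [i-PrPPh3]I, KN(SiMe3)2, THF, 0 °C; then 7, −78 to −20 °C
Reagents that add atoms: isopropyltriphenylphosphonium iodide CC(C)[P+](c1ccccc1)(c1ccccc1)c1ccccc1.[I-]
Why: Wittig olefination with the non-stabilised isopropylidene ylide converts the aldehyde into the trisubstituted alkene (no E/Z question) at −78 °C, faster than enolisation of the α-stereocenter C-4 or attack on the acetates, so C-4 is kept.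

**Step 6**
Reactants: 8 [(2S,3S,4R)-2-acetoxy-3-{2-[(tert-butyldimethylsilyl)oxy]ethyl}-4-(2-methylprop-1-en-1-yl)-3,4-dihydro-2H-pyran-5-yl]methyl acetate
Product: 9 [(2S,3S,4R)-2-acetoxy-3-(2-hydroxyethyl)-4-(2-methylprop-1-en-1-yl)-3,4-dihydro-2H-pyran-5-yl]methyl acetate
Conditions: HF·pyridine, pyridine, THF, 0 °C
Reagents that add atoms: none
Why: Buffered fluoride desilylation removes the primary silyl ether without touching the acetates, the acetoxy acetal or the enol ether; no stereocenter is affected.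

**Step 7**
Reactants: 9 [(2S,3S,4R)-2-acetoxy-3-(2-hydroxyethyl)-4-(2-methylprop-1-en-1-yl)-3,4-dihydro-2H-pyran-5-yl]methyl acetate
Product: 10 [(2S,3S,4R)-2-acetoxy-4-(2-methylprop-1-en-1-yl)-3-(2-oxoethyl)-3,4-dihydro-2H-pyran-5-yl]methyl acetate
Conditions: Dess–Martin periodinane, pyridine, CH2Cl2, 0 °C to rt
Reagents that add atoms: none
Why: Dess–Martin oxidation gives the aldehyde under buffered, non-epimerising conditions; the new carbonyl is not α to any stereocenter.

**Step 8**
Reactants: 10 [(2S,3S,4R)-2-acetoxy-4-(2-methylprop-1-en-1-yl)-3-(2-oxoethyl)-3,4-dihydro-2H-pyran-5-yl]methyl acetate; 11 prop-2-ynal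
Product: 13 [(2S,3R,4R)-2-acetoxy-3-[(1E)-1-formylbut-1-en-3-yn-1-yl]-4-(2-methylprop-1-en-1-yl)-3,4-dihydro-2H-pyran-5-yl]methyl acetate, via aldol adduct 12 (not isolated)
Conditions: [Bn2NH2][O2CCF3] (20 mol %), 11 (1.5 equiv, slow addition), toluene, 0 °C to rt
Reagents that add atoms: none
Why: Amine-salt catalysed cross-aldol condensation (enamine of 10 adds to the non-enolisable ynal, then E1cB dehydration) gives the thermodynamically preferred (E)-2-substituted enal, in which the ethynyl group is cis to the pyran substituent as ring closure requires; no new stereocenter remains.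

**Step 9**
Reactants: 13 [(2S,3R,4R)-2-acetoxy-3-[(1E)-1-formylbut-1-en-3-yn-1-yl]-4-(2-methylprop-1-en-1-yl)-3,4-dihydro-2H-pyran-5-yl]methyl acetate
Product: 14 CNP0263020.2 (target)
Conditions: [(t-Bu)2(2-biphenylyl)P]Au(NCCH3)SbF6 (5 mol %), Ph2SO (2 equiv), CH2Cl2, −20 °C to rt
Reagents that add atoms: diphenyl sulfoxide O=S(c1ccccc1)c1ccccc1
Why: Proposed new method: a gold-catalysed 7-endo-dig enyne cycloisomerisation with oxidative interception, in which the cationic gold complex activates the terminal alkyne of the ynenal (its terminal carbon is the vinylogous electrophilic position), the trisubstituted alkene attacks that carbon to give a cyclopropyl gold carbene (both alkene carbons bond to the alkyne terminus, hence a cis-fused bicyclo[5.1.0] unit) and diphenyl sulfoxide transfers oxygen to the carbene carbon to give the ketone; allylic 1,3-strain holds H-4 in the plane of the 2-methylprop-1-enyl group, so the alkyne, tethered through C-3, adds to the alkene face anti to C-5, which sets both cyclopropane carbons (S next to the ketone, R next to the ring fusion); the closest known reaction types are gold-catalysed 1,6-enyne cycloisomerisation with sulfoxide oxidation of the carbene and gold-catalysed alkyne oxidation/cyclopropanation to bicyclo[3.1.0] and bicyclo[4.1.0] ketones, not shown for seven-membered rings or ynenals.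

**Compound list**

1 | furan-3-ylmethanol | OCc1ccoc1 | starting material
2 | furan-3-ylmethyl acetate | CC(=O)OCc1ccoc1 | intermediate
3 | (2Z)-2-(acetoxymethyl)but-2-enedial | CC(=O)OC/C(C=O)=C/C=O | intermediate
4 | (2E)-2-(acetoxymethyl)but-2-enedial | CC(=O)OC/C(C=O)=C\C=O | intermediate
5 | tert-butyl(but-3-yn-1-yloxy)dimethylsilane | C#CCCO[Si](C)(C)C(C)(C)C | starting material
6 | (1Z)-4-[(tert-butyldimethylsilyl)oxy]but-1-en-1-yl acetate | CC(=O)O/C=C\CCO[Si](C)(C)C(C)(C)C | intermediate
7 | [(2S,3S,4R)-2-acetoxy-3-{2-[(tert-butyldimethylsilyl)oxy]ethyl}-4-formyl-3,4-dihydro-2H-pyran-5-yl]methyl acetate | CC(=O)OCC1=CO[C@@H](OC(C)=O)[C@@H](CCO[Si](C)(C)C(C)(C)C)[C@H]1C=O | intermediate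
8 | [(2S,3S,4R)-2-acetoxy-3-{2-[(tert-butyldimethylsilyl)oxy]ethyl}-4-(2-methylprop-1-en-1-yl)-3,4-dihydro-2H-pyran-5-yl]methyl acetate | CC(=O)OCC1=CO[C@@H](OC(C)=O)[C@@H](CCO[Si](C)(C)C(C)(C)C)[C@H]1C=C(C)C | intermediate
9 | [(2S,3S,4R)-2-acetoxy-3-(2-hydroxyethyl)-4-(2-methylprop-1-en-1-yl)-3,4-dihydro-2H-pyran-5-yl]methyl acetate | CC(=O)OCC1=CO[C@@H](OC(C)=O)[C@@H](CCO)[C@H]1C=C(C)C | intermediate
10 | [(2S,3S,4R)-2-acetoxy-4-(2-methylprop-1-en-1-yl)-3-(2-oxoethyl)-3,4-dihydro-2H-pyran-5-yl]methyl acetate | CC(=O)OCC1=CO[C@@H](OC(C)=O)[C@@H](CC=O)[C@H]1C=C(C)C | intermediate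
11 | prop-2-ynal | C#CC=O | starting material
12 | [(2S,3R,4R)-2-acetoxy-3-(1-formyl-2-hydroxybut-3-yn-1-yl)-4-(2-methylprop-1-en-1-yl)-3,4-dihydro-2H-pyran-5-yl]methyl acetate (both epimers at each side-chain carbon) | CC(=O)OCC1=CO[C@@H](OC(C)=O)[C@@H](C(C=O)C(O)C#C)[C@H]1C=C(C)C | intermediate
13 | [(2S,3R,4R)-2-acetoxy-3-[(1E)-1-formylbut-1-en-3-yn-1-yl]-4-(2-methylprop-1-en-1-yl)-3,4-dihydro-2H-pyran-5-yl]methyl acetate | CC(=O)OCC1=CO[C@@H](OC(C)=O)[C@@H](/C(C=O)=C\C#C)[C@H]1C=C(C)C | intermediate
14 | CNP0263020.2: 2-acetoxy-5-(acetoxymethyl)-3,4-dihydro-2H-pyran cis-fused at C-3/C-4 to a 3-formylcyclohept-2-en-1-one whose ketone is flanked by a cis-fused gem-dimethylcyclopropane; acetal carbon S, ring-fusion carbon next to it R, other ring-fusion carbon R, cyclopropane CH next to the ketone S, other cyclopropane CH R | CC(=O)OCC1=CO[C@@H](OC(C)=O)[C@H]2C(C=O)=CC(=O)[C@H]3[C@@H]([C@@H]12)C3(C)C | target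

**Step count and risks**

Total steps: 9. Longest linear sequence: 8 (steps 1, 2, 4, 5, 6, 7, 8, 9; step 3 is the side branch).

The three steps most likely to fail are steps 4, 8 and 9; steps 4 and 9 are the proposed new methods.

Step 4 (new cycloaddition; the enol ester may be too weak a dienophile, or ee may be low). The fallback sets out from dial 4 and alkyne 5 and comes back at 8, using the established Lewis-acid route with an enol ether. Alkyne 5 is converted by rhodium-catalysed anti-Markovnikov addition of ethanol, with (1,5-cyclooctadiene)(8-quinolinolato)rhodium, into the (Z)-enol ether tert-butyl{[(3Z)-4-ethoxybut-3-en-1-yl]oxy}dimethylsilane F1. F1 and 4 then undergo the known endo-selective hetero-Diels–Alder reaction of enals with enol ethers, catalysed by the chloride complex of trivalent chromium with the tridentate Schiff base from 3-(1-adamantyl)-2-hydroxy-5-methylbenzaldehyde and cis-1-aminoindan-2-ol (4 Å sieves, rt), to give the all-cis 2-ethoxy acetal [(2R,3S,4R)-2-ethoxy-3-{2-[(tert-butyldimethylsilyl)oxy]ethyl}-4-formyl-3,4-dihydro-2H-pyran-5-yl]methyl acetate F2. Wittig olefination as in step 5 gives the 2-methylprop-1-enyl compound [(2R,3S,4R)-2-ethoxy-3-{2-[(tert-butyldimethylsilyl)oxy]ethyl}-4-(2-methylprop-1-en-1-yl)-3,4-dihydro-2H-pyran-5-yl]methyl acetate F3. Acetolysis (Ac2O, cat. BF3·OEt2, CH2Cl2, −40 °C) then exchanges ethoxy for acetoxy and returns to 8. The anomeric configuration is then set by the exchange rather than by the cycloaddition, so the wrong anomer may have to be separated.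

Step 8 (the free terminal ynal can be consumed by conjugate addition of the amine catalyst). The fallback sets out from 10 and comes back at 13. Aldehyde 10 is condensed (pyrrolidine/benzoic acid, CH2Cl2) with 3-(trimethylsilyl)prop-2-ynal, whose silyl group blocks the alkyne terminus, to give the silyl ynenal [(2S,3R,4R)-2-acetoxy-3-[(1E)-1-formyl-4-(trimethylsilyl)but-1-en-3-yn-1-yl]-4-(2-methylprop-1-en-1-yl)-3,4-dihydro-2H-pyran-5-yl]methyl acetate F4. C-desilylation with tetrabutylammonium fluoride buffered with acetic acid (THF, −20 °C) then gives 13.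

Step 9 (new gold cyclisation; possible failures are oxygen transfer to the wrong alkyne carbon, 6-exo closure, or attack by the ring enol ether). The fallback sets out from 10 and comes back at 14, using the classical intramolecular diazoketone cyclopropanation with the aldehyde masked:
- Condensation of 10 with methylglyoxal under the step 8 conditions gives the keto-enal [(2S,3R,4R)-2-acetoxy-3-[(1E)-1-formyl-3-oxobut-1-en-1-yl]-4-(2-methylprop-1-en-1-yl)-3,4-dihydro-2H-pyran-5-yl]methyl acetate F5.
- Aldehyde-selective reduction (NaBH4, 0.3 equiv, EtOH/CH2Cl2, −78 °C) gives the hydroxy enone F6.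
- Silylation (TBSCl, imidazole) gives the silyl ether F7.
- Trifluoroacetylation (LiN(SiMe3)2, CF3CO2CH2CF3, THF, −78 °C) gives the trifluoroacetyl diketone F8.
- Diazo transfer (MsN3, Et3N, H2O, MeCN) gives the vinyl diazoketone F9.
- Rh2(OAc)4 (CH2Cl2, slow addition) closes the ring to the tricyclic silyl ether F10, with the same allylic-strain control as in step 9.
- HF·pyridine gives the tricyclic allylic alcohol F11, and MnO2 oxidises it to 14.

**Further compounds**

F1 | step 4 | tert-butyl{[(3Z)-4-ethoxybut-3-en-1-yl]oxy}dimethylsilane | CCO/C=C\CCO[Si](C)(C)C(C)(C)C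
F2 | step 4 | [(2R,3S,4R)-2-ethoxy-3-{2-[(tert-butyldimethylsilyl)oxy]ethyl}-4-formyl-3,4-dihydro-2H-pyran-5-yl]methyl acetate | CC(=O)OCC1=CO[C@@H](OCC)[C@@H](CCO[Si](C)(C)C(C)(C)C)[C@H]1C=O
F3 | step 4 | [(2R,3S,4R)-2-ethoxy-3-{2-[(tert-butyldimethylsilyl)oxy]ethyl}-4-(2-methylprop-1-en-1-yl)-3,4-dihydro-2H-pyran-5-yl]methyl acetate | CC(=O)OCC1=CO[C@@H](OCC)[C@@H](CCO[Si](C)(C)C(C)(C)C)[C@H]1C=C(C)C
F4 | step 8 | [(2S,3R,4R)-2-acetoxy-3-[(1E)-1-formyl-4-(trimethylsilyl)but-1-en-3-yn-1-yl]-4-(2-methylprop-1-en-1-yl)-3,4-dihydro-2H-pyran-5-yl]methyl acetate | CC(=O)OCC1=CO[C@@H](OC(C)=O)[C@@H](/C(C=O)=C\C#C[Si](C)(C)C)[C@H]1C=C(C)C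
F5 | step 9 | [(2S,3R,4R)-2-acetoxy-3-[(1E)-1-formyl-3-oxobut-1-en-1-yl]-4-(2-methylprop-1-en-1-yl)-3,4-dihydro-2H-pyran-5-yl]methyl acetate | CC(=O)OCC1=CO[C@@H](OC(C)=O)[C@@H](/C(C=O)=C\C(C)=O)[C@H]1C=C(C)C
F6 | step 9 | [(2S,3R,4R)-2-acetoxy-3-[(2E)-1-hydroxy-4-oxopent-2-en-2-yl]-4-(2-methylprop-1-en-1-yl)-3,4-dihydro-2H-pyran-5-yl]methyl acetate | CC(=O)OCC1=CO[C@@H](OC(C)=O)[C@@H](/C(CO)=C\C(C)=O)[C@H]1C=C(C)C
F7 | step 9 | [(2S,3R,4R)-2-acetoxy-3-[(2E)-1-[(tert-butyldimethylsilyl)oxy]-4-oxopent-2-en-2-yl]-4-(2-methylprop-1-en-1-yl)-3,4-dihydro-2H-pyran-5-yl]methyl acetate | CC(=O)OCC1=CO[C@@H](OC(C)=O)[C@@H](/C(CO[Si](C)(C)C(C)(C)C)=C\C(C)=O)[C@H]1C=C(C)C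
F8 | step 9 | [(2S,3R,4R)-2-acetoxy-3-[(2E)-1-[(tert-butyldimethylsilyl)oxy]-7,7,7-trifluoro-4,6-dioxohept-2-en-2-yl]-4-(2-methylprop-1-en-1-yl)-3,4-dihydro-2H-pyran-5-yl]methyl acetate | CC(=O)OCC1=CO[C@@H](OC(C)=O)[C@@H](/C(CO[Si](C)(C)C(C)(C)C)=C\C(=O)CC(=O)C(F)(F)F)[C@H]1C=C(C)C
F9 | step 9 | [(2S,3R,4R)-2-acetoxy-3-[(2E)-1-[(tert-butyldimethylsilyl)oxy]-5-diazo-4-oxopent-2-en-2-yl]-4-(2-methylprop-1-en-1-yl)-3,4-dihydro-2H-pyran-5-yl]methyl acetate | CC(=O)OCC1=CO[C@@H](OC(C)=O)[C@@H](/C(CO[Si](C)(C)C(C)(C)C)=C\C(=O)C=[N+]=[N-])[C@H]1C=C(C)C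
F10 | step 9 | tricyclic silyl ether: compound 14 with CH2OSi(t-Bu)Me2 in place of the formyl group, same configuration at all five stereocentres | CC(=O)OCC1=CO[C@@H](OC(C)=O)[C@H]2C(CO[Si](C)(C)C(C)(C)C)=CC(=O)[C@H]3[C@@H]([C@@H]12)C3(C)C
F11 | step 9 | tricyclic allylic alcohol: compound 14 with CH2OH in place of the formyl group, same configuration at all five stereocentres | CC(=O)OCC1=CO[C@@H](OC(C)=O)[C@H]2C(CO)=CC(=O)[C@H]3[C@@H]([C@@H]12)C3(C)C
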